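A mole of electrophile coupled in eta costs me two moles of nucleophile if the acid set free stays in the flask: one mole reacts and one is protonated.

    electrophile + nucleophile → acid set free + target (k1 = 0.10 /M/s)
    nucleophile + acid set free ⇌ protonated nucleophile, settled at all times (K2 = 7200 /M)
    electrophile + target → side product (k3 = 0.029 /M/s)
    acid set free → by-product carried off (k4 = 0.0025 /s)
    nucleophile + target ⇌ idle adduct, settled at all times (K5 = 87 /M)

| flask | electrophile | nucleophile | time |
|---|---|---|---|
| eta | 0.20 M | 1.10 equiv | 4.0 min |
| theta | 0.20 M | 1.40 equiv | 4.0 min |
| epsilon | 0.20 M | 1.90 equiv | 4.0 min |

- percent here means electrophile units held: one side product counts as two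
- what is said of target includes idle adduct
- run time (eta): 4.0 min

* part of the electrophile that has reacted at the end, eta
* part of the electrophile that has reacted at the end, theta
* part of the electrophile that has reacted at the end, epsilon
* what raising the equivalents of nucleophile from its lowest to its highest value here does to the part of the electrophile that has reacted (changes below 5 percentage points count as none) (no change / it falls / it rises)

I write the balance of the nucleophile per mole of electrophile charged. At the start of eta, the protonation constant times [nucleophile] is 1600, the ratio of protonated nucleophile to acid set free at balance, so hardly any of the acid stands free for its loss, whose half-life is 4.6 min. I therefore take the two-mole price for this run, and on it, with no nucleophile in idle adduct, eta can pay for 55.0% of its electrophile. This is the coupling ceiling: half the equivalents charged, which makes the nucleophile the effective limiting reagent in eta, despite its nominal excess.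

Theta looks nearly the same, at 1.40 equiv against 1.10 equiv, but its ceiling is 70.0%. The coupling half-life as charged in eta, 0.53 min, is short against the 4.0 min run, so I expect eta and theta to end near their ceilings, not at full conversion. Two corrections pull opposite ways: the side reaction consumes electrophile without spending nucleophile, and the idle adduct holds nucleophile back. I commit to the ceilings themselves, 55.0% for eta, 70.0% for theta and 95.0% for epsilon, a rise of 40 percentage points.

The forecast gives 58%, 69% and 78%, and says it rises. It stands below me on epsilon. Its ground: “Each coupling effectively costs two nucleophiles”.

The simulation gives 58.6%, 67.3% and 79.0%: it rises, by 20 points. At the end of eta, 3.0% of the nucleophile stands free, less than the 41% of the electrophile left. Each side product holds one coupling and one extra electrophile, so the couplings in eta are target plus half the side product, 47.4%, against the ceiling of 55.0%. The idle adduct, one nucleophile per target, stands in eta at 13.2% of the electrophile charged at that moment.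

In the neighbour of epsilon charged with 0.470 equiv of nucleophile, the ceiling is 23.5%. That flask computes to 22.9% couplings and 32.9% of its electrophile reacted.

The numbers were set for the occasion; the rest is arithmetic.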